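**Plan**
- Retrosynthetic cuts, in order: the O7–Si bond; O1–C2 (opens the dihydrofuran ring); the three O–benzyl bonds; C2–C3 (benzylic alkylation); C3a–C3 (aryl–CH2); the acrylate C=C.
- Forward: 5-bromovanillin is built into the ring A arylacetic acid (O1 benzyl, O7 triisopropylsilyl, E-acrylate). Its oxazolidinone imide is alkylated with the ring B benzyl bromide, which joins the chain. Methyl ester formation and debenzylation follow, then the only ring closure, then desilylation.
- Enabling feature: C2 is the benzylic carbon para to O4' of the ring B catechol (O3'/O4'), and O1 on C7a of ring A is one five-membered ring away. Oxidising ring B makes C2 a quinone methide carbon that O1 captures.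
- Stereochemistry: C3 comes from (S)-4-benzyl-2-oxazolidinone (Evans alkylation; 2S in the open chain becomes 3R in the target by a priority change only). C2 (R) is induced by C3 in the trans-selective closure. The alkene is E from a stabilised ylide.

Key step: step 14

Remark: O7 carries a triisopropylsilyl (TIPS) group because it must pass TFA, LiOOH and BCl3 and should not migrate to O1; hydrogenolysis is never used because of the acrylate.

**Step 1**
Reactants: 1 5-bromovanillin
Product: 2 3-bromo-4,5-dihydroxybenzaldehyde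
Conditions: AlCl3, pyridine, CH2Cl2, reflux; then aq. HCl
Reagents that add atoms: none
Why: Lewis-acid demethylation of an ortho-hydroxy aryl methyl ether, in which aluminium chelated between the phenoxide and the methoxy oxygen activates the methyl group for SN2 removal by pyridine while the aldehyde and aryl bromide are untouched.

**Step 2**
Reactants: 2 3-bromo-4,5-dihydroxybenzaldehyde
Product: 3 4-(benzyloxy)-3-bromo-5-hydroxybenzaldehyde
Conditions: BnBr (1.05 equiv.), NaHCO3, NaI (cat.), DMF, 40 °C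
Reagents that add atoms: benzyl bromide, BrCc1ccccc1
Why: Williamson ether synthesis under pKa control, since the 4-OH (para to the formyl group, ortho to bromine) is much the more acidic phenol and is the only one ionised by bicarbonate, as in the known 4-O-selective alkylation of 3,4-dihydroxybenzaldehyde.

**Step 3**
Reactants: 3 4-(benzyloxy)-3-bromo-5-hydroxybenzaldehyde
Product: 4 4-(benzyloxy)-3-bromo-5-(triisopropylsilyloxy)benzaldehyde
Conditions: TIPSCl, imidazole, DMF, rt
Reagents that add atoms: chlorotriisopropylsilane, CC(C)[Si](Cl)(C(C)C)C(C)C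
Why: Imidazole-promoted silylation of the remaining, unhindered phenol.

**Step 4**
Reactants: 4 4-(benzyloxy)-3-bromo-5-(triisopropylsilyloxy)benzaldehyde
Product: 5 methyl (E)-3-[4-(benzyloxy)-3-bromo-5-(triisopropylsilyloxy)phenyl]prop-2-enoate
Conditions: Ph3P=CHCO2Me, toluene, 80 °C
Reagents that add atoms: methyl (triphenylphosphoranylidene)acetate, COC(=O)C=P(c1ccccc1)(c1ccccc1)c1ccccc1
Why: Wittig olefination with a stabilised ylide, which should give the E-acrylate and leaves the aryl bromide and the silyl ether alone.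

**Step 5**
Reactants: 5 methyl (E)-3-[4-(benzyloxy)-3-bromo-5-(triisopropylsilyloxy)phenyl]prop-2-enoate
Product: 6 tert-butyl 2-{2-(benzyloxy)-5-[(E)-3-methoxy-3-oxoprop-1-enyl]-3-(triisopropylsilyloxy)phenyl}acetate
Conditions: BrZnCH2CO2t-Bu (1.5 equiv., THF solution), Pd2(dba)3 (2 mol%), XPhos (8 mol%), THF, 50 °C
Reagents that add atoms: (2-tert-butoxy-2-oxoethyl)zinc bromide, CC(C)(C)OC(=O)C[Zn]Br
Why: Negishi-type alpha-arylation of a Reformatsky reagent with an aryl bromide under zerovalent palladium/biarylphosphine catalysis, in which the weakly basic zinc enolate should spare the methyl acrylate, the silyl ether and the benzyl ether.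

**Step 6**
Reactants: 6 tert-butyl arylacetate
Product: 7 2-{2-(benzyloxy)-5-[(E)-3-methoxy-3-oxoprop-1-enyl]-3-(triisopropylsilyloxy)phenyl}acetic acid
Conditions: TFA/CH2Cl2 (1:4), 0 °C to rt
Reagents that add atoms: none
Why: Acidolysis of the tert-butyl ester (E1 loss of isobutene), to which the conjugated methyl ester, the aryl benzyl ether and the aryl TIPS ether should be stable.

**Step 7**
Reactants: 7 ring A arylacetic acid; 8 (S)-4-benzyl-2-oxazolidinone
Product: 10 (4S)-4-benzyl-3-(2-{2-(benzyloxy)-5-[(E)-3-methoxy-3-oxoprop-1-enyl]-3-(triisopropylsilyloxy)phenyl}acetyl)oxazolidin-2-one, via mixed pivalic anhydride 9 (not isolated)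
Conditions: PivCl, Et3N, THF, −20 °C; then 8, LiCl, −20 °C to rt
Reagents that add atoms: none
Why: N-acylation of the oxazolidinone through a mixed anhydride with LiCl/Et3N activation, the nitrogen attacking the less hindered arylacetyl carbonyl of 9.

**Step 8**
Reactants: 11 3,4-bis(benzyloxy)benzaldehyde
Product: 12 [3,4-bis(benzyloxy)phenyl]methanol
Conditions: NaBH4, MeOH/THF, 0 °C
Reagents that add atoms: none
Why: Borohydride reduction of an aromatic aldehyde to the benzylic alcohol.

**Step 9**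
Reactants: 12 [3,4-bis(benzyloxy)phenyl]methanol
Product: 13 1,2-bis(benzyloxy)-4-(bromomethyl)benzene
Conditions: PBr3, CH2Cl2, 0 °C; used at once
Reagents that add atoms: phosphorus tribromide, BrP(Br)Br
Why: Conversion of an electron-rich benzylic alcohol into the bromide by SN2 displacement on its phosphite ester.

**Step 10**
Reactants: 10 ring A arylacetyl imide; 13 1,2-bis(benzyloxy)-4-(bromomethyl)benzene
Product: 15 (4S)-4-benzyl-3-[(2S)-2-{2-(benzyloxy)-5-[(E)-3-methoxy-3-oxoprop-1-enyl]-3-(triisopropylsilyloxy)phenyl}-3-[3,4-bis(benzyloxy)phenyl]propanoyl]oxazolidin-2-one, via sodium Z-enolate 14 (not isolated)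
Conditions: NaN(SiMe3)2 (1.05 equiv.), THF, −78 °C; then 13 (1.3 equiv.), −78 to −40 °C
Reagents that add atoms: none
Why: Evans asymmetric alkylation, in which the sodium-chelated Z-enolate 14 is shielded on one face by the auxiliary benzyl group so that the benzylic bromide enters from the other face and sets the future C3 as 2S; the activated bromide should react faster with the stabilised enolate than the conjugated ester does.

**Step 11**
Reactants: 15 alkylated imide
Product: 17 (2S)-2-{2-(benzyloxy)-5-[(E)-3-methoxy-3-oxoprop-1-enyl]-3-(triisopropylsilyloxy)phenyl}-3-[3,4-bis(benzyloxy)phenyl]propanoic acid, via lithium peroxycarboxylate 16 (not isolated)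
Conditions: LiOH, H2O2, THF/H2O (3:1), 0 °C; then aq. Na2SO3; then 1 M HCl to pH 3
Reagents that add atoms: hydrogen peroxide, OO
Why: Hydroperoxide cleavage of the N-acyloxazolidinone, where LiOOH attacks the exocyclic carbonyl and is too weakly basic to epimerise the alpha-aryl centre, sulfite then reducing peroxy salt 16; any acrylate ester hydrolysed here would be re-formed in step 12.

**Step 12**
Reactants: 17 (2S)-diarylpropanoic acid
Product: 18 methyl (2S)-2-{2-(benzyloxy)-5-[(E)-3-methoxy-3-oxoprop-1-enyl]-3-(triisopropylsilyloxy)phenyl}-3-[3,4-bis(benzyloxy)phenyl]propanoate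
Conditions: TMSCHN2, toluene/MeOH (4:1), 0 °C to rt
Reagents that add atoms: (trimethylsilyl)diazomethane, C[Si](C)(C)C=[N+]=[N-]
Why: Methyl ester formation from the acid with a diazoalkane under neutral conditions, which leaves the alpha-aryl stereocentre untouched.

**Step 13**
Reactants: 18 tribenzyl methyl ester
Product: 19 methyl (2S)-3-(3,4-dihydroxyphenyl)-2-{2-hydroxy-5-[(E)-3-methoxy-3-oxoprop-1-enyl]-3-(triisopropylsilyloxy)phenyl}propanoate
Conditions: BCl3 (1 M in CH2Cl2, 6 equiv.), pentamethylbenzene (9 equiv.), CH2Cl2, −78 °C; then MeOH, −78 °C to rt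
Reagents that add atoms: none
Why: Lewis-acid debenzylation of aryl benzyl ethers with a non-basic benzyl cation scavenger at low temperature, a method known to spare esters, alkenes and silyl ethers; the methanol quench keeps the 2-hydroxyaryl ester open.

**Step 14**
Reactants: 19 O7-silylated triphenol
Product: 22 methyl (2R,3R)-2-(3,4-dihydroxyphenyl)-5-[(E)-3-methoxy-3-oxoprop-1-enyl]-7-(triisopropylsilyloxy)-2,3-dihydro-1-benzofuran-3-carboxylate, via ortho-quinone 20 (not isolated), via para-quinone methide 21 (not isolated)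
Conditions: NaIO4 (1.0 equiv.), MeCN/aq. NaH2PO4–Na2HPO4 buffer pH 7 (1:1), argon, 0 °C to rt
Reagents that add atoms: none
Why: Proposed new method: periodate oxidises through a cyclic ester and so needs two adjacent free hydroxyls, which should convert only the ring B catechol into ortho-quinone 20; loss of one of the two C2–H protons to the buffer then tautomerises 20 to the 2-hydroxy para-quinone methide 21, whose exocyclic C2 is para to O4', and the O1 phenol adds to C2 as ring B rearomatises to the catechol. The closest known reaction types are nucleophile capture by quinone methides formed by tautomerisation of 4-alkyl-ortho-quinones, and the phenol-onto-quinone-methide closure that ends the oxidative 8–5' coupling of ferulate esters to trans-dihydrobenzofurans. The dihydrofuran ring (O1, C7a, C3a, C3, C2) closes 5-exo-trig, because the attacked C2=C1' bond lies outside the new ring. C2 is planar in 21 and its configuration is set by C3: in the envelope transition state the quinonoid ring takes the face anti to the C3 ester, which should give the trans (2R,3R) isomer, also the more stable one. The step needs selection between the rings, secured by the single free hydroxyl and the acrylate deactivation of ring A and by one equivalent of oxidant; it also needs O1 closure to outrun loss of H3 from 21, secured by five-membered intramolecular delivery of an acidic, partly ionised phenol. The silyl group should stay on O7 because O1 is the more acidic and more hindered oxygen.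

**Step 15**
Reactants: 22 7-O-TIPS ether of the target
Product: 23 methyl (2R,3R)-2-(3,4-dihydroxyphenyl)-7-hydroxy-5-[(E)-3-methoxy-3-oxoprop-1-enyl]-2,3-dihydro-1-benzofuran-3-carboxylate (CNP0529351.1)
Conditions: TBAF (1.2 equiv.), AcOH (1.2 equiv.), THF, 0 °C
Reagents that add atoms: none
Why: Fluoride cleavage of an aryl silyl ether, buffered with acetic acid so that the C3 ester is not epimerised and the ring is not opened by beta-elimination of O1.

**Compound list**
1 | 5-bromovanillin (3-bromo-4-hydroxy-5-methoxybenzaldehyde) | COc1cc(C=O)cc(Br)c1O | starting material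
2 | 3-bromo-4,5-dihydroxybenzaldehyde | O=Cc1cc(O)c(O)c(Br)c1 | intermediate
3 | 4-(benzyloxy)-3-bromo-5-hydroxybenzaldehyde | O=Cc1cc(O)c(OCc2ccccc2)c(Br)c1 | intermediate
4 | 4-(benzyloxy)-3-bromo-5-(triisopropylsilyloxy)benzaldehyde | O=Cc1cc(O[Si](C(C)C)(C(C)C)C(C)C)c(OCc2ccccc2)c(Br)c1 | intermediate
5 | methyl (E)-3-[4-(benzyloxy)-3-bromo-5-(triisopropylsilyloxy)phenyl]prop-2-enoate | COC(=O)/C=C/c1cc(O[Si](C(C)C)(C(C)C)C(C)C)c(OCc2ccccc2)c(Br)c1 | intermediate
6 | tert-butyl 2-{2-(benzyloxy)-5-[(E)-3-methoxy-3-oxoprop-1-enyl]-3-(triisopropylsilyloxy)phenyl}acetate | COC(=O)/C=C/c1cc(O[Si](C(C)C)(C(C)C)C(C)C)c(OCc2ccccc2)c(CC(=O)OC(C)(C)C)c1 | intermediate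
7 | 2-{2-(benzyloxy)-5-[(E)-3-methoxy-3-oxoprop-1-enyl]-3-(triisopropylsilyloxy)phenyl}acetic acid | COC(=O)/C=C/c1cc(O[Si](C(C)C)(C(C)C)C(C)C)c(OCc2ccccc2)c(CC(=O)O)c1 | intermediate
8 | (S)-4-benzyl-2-oxazolidinone | O=C1N[C@@H](Cc2ccccc2)CO1 | starting material
9 | mixed anhydride of acid 7 with pivalic acid (formed in the flask) | COC(=O)/C=C/c1cc(O[Si](C(C)C)(C(C)C)C(C)C)c(OCc2ccccc2)c(CC(=O)OC(=O)C(C)(C)C)c1 | intermediate
10 | (4S)-4-benzyl-3-(2-{2-(benzyloxy)-5-[(E)-3-methoxy-3-oxoprop-1-enyl]-3-(triisopropylsilyloxy)phenyl}acetyl)oxazolidin-2-one | COC(=O)/C=C/c1cc(O[Si](C(C)C)(C(C)C)C(C)C)c(OCc2ccccc2)c(CC(=O)N2[C@@H](Cc3ccccc3)COC2=O)c1 | intermediate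
11 | 3,4-bis(benzyloxy)benzaldehyde | O=Cc1ccc(OCc2ccccc2)c(OCc2ccccc2)c1 | starting material
12 | [3,4-bis(benzyloxy)phenyl]methanol | OCc1ccc(OCc2ccccc2)c(OCc2ccccc2)c1 | intermediate
13 | 1,2-bis(benzyloxy)-4-(bromomethyl)benzene | BrCc1ccc(OCc2ccccc2)c(OCc2ccccc2)c1 | intermediate
14 | sodium Z-enolate of imide 10 (formed in the flask) | COC(=O)/C=C/c1cc(O[Si](C(C)C)(C(C)C)C(C)C)c(OCc2ccccc2)c(/C=C(\[O-])N2[C@@H](Cc3ccccc3)COC2=O)c1.[Na+] | intermediate
15 | (4S)-4-benzyl-3-[(2S)-2-{2-(benzyloxy)-5-[(E)-3-methoxy-3-oxoprop-1-enyl]-3-(triisopropylsilyloxy)phenyl}-3-[3,4-bis(benzyloxy)phenyl]propanoyl]oxazolidin-2-one | COC(=O)/C=C/c1cc(O[Si](C(C)C)(C(C)C)C(C)C)c(OCc2ccccc2)c([C@@H](C(=O)N2[C@@H](Cc3ccccc3)COC2=O)Cc2ccc(OCc3ccccc3)c(OCc3ccccc3)c2)c1 | intermediate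
16 | lithium (2S)-peroxycarboxylate of acid 17 (formed in the flask) | COC(=O)/C=C/c1cc(O[Si](C(C)C)(C(C)C)C(C)C)c(OCc2ccccc2)c([C@@H](C(=O)O[O-])Cc2ccc(OCc3ccccc3)c(OCc3ccccc3)c2)c1.[Li+] | intermediate
17 | (2S)-2-{2-(benzyloxy)-5-[(E)-3-methoxy-3-oxoprop-1-enyl]-3-(triisopropylsilyloxy)phenyl}-3-[3,4-bis(benzyloxy)phenyl]propanoic acid | COC(=O)/C=C/c1cc(O[Si](C(C)C)(C(C)C)C(C)C)c(OCc2ccccc2)c([C@@H](C(=O)O)Cc2ccc(OCc3ccccc3)c(OCc3ccccc3)c2)c1 | intermediate
18 | methyl (2S)-2-{2-(benzyloxy)-5-[(E)-3-methoxy-3-oxoprop-1-enyl]-3-(triisopropylsilyloxy)phenyl}-3-[3,4-bis(benzyloxy)phenyl]propanoate | COC(=O)/C=C/c1cc(O[Si](C(C)C)(C(C)C)C(C)C)c(OCc2ccccc2)c([C@@H](C(=O)OC)Cc2ccc(OCc3ccccc3)c(OCc3ccccc3)c2)c1 | intermediate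
19 | methyl (2S)-3-(3,4-dihydroxyphenyl)-2-{2-hydroxy-5-[(E)-3-methoxy-3-oxoprop-1-enyl]-3-(triisopropylsilyloxy)phenyl}propanoate | COC(=O)/C=C/c1cc(O[Si](C(C)C)(C(C)C)C(C)C)c(O)c([C@@H](C(=O)OC)Cc2ccc(O)c(O)c2)c1 | intermediate
20 | methyl (2S)-3-(3,4-dioxocyclohexa-1,5-dien-1-yl)-2-{2-hydroxy-5-[(E)-3-methoxy-3-oxoprop-1-enyl]-3-(triisopropylsilyloxy)phenyl}propanoate (ortho-quinone, formed in the flask) | COC(=O)/C=C/c1cc(O[Si](C(C)C)(C(C)C)C(C)C)c(O)c([C@@H](C(=O)OC)CC2=CC(=O)C(=O)C=C2)c1 | intermediate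
21 | methyl (2S)-3-(3-hydroxy-4-oxocyclohexa-2,5-dien-1-ylidene)-2-{2-hydroxy-5-[(E)-3-methoxy-3-oxoprop-1-enyl]-3-(triisopropylsilyloxy)phenyl}propanoate (para-quinone methide, formed in the flask, exocyclic geometry not defined) | COC(=O)/C=C/c1cc(O[Si](C(C)C)(C(C)C)C(C)C)c(O)c([C@@H](C(=O)OC)C=C2C=CC(=O)C(O)=C2)c1 | intermediate
22 | methyl (2R,3R)-2-(3,4-dihydroxyphenyl)-5-[(E)-3-methoxy-3-oxoprop-1-enyl]-7-(triisopropylsilyloxy)-2,3-dihydro-1-benzofuran-3-carboxylate | COC(=O)/C=C/c1cc(O[Si](C(C)C)(C(C)C)C(C)C)c2c(c1)[C@@H](C(=O)OC)[C@H](c1ccc(O)c(O)c1)O2 | intermediate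
23 | methyl (2R,3R)-2-(3,4-dihydroxyphenyl)-7-hydroxy-5-[(E)-3-methoxy-3-oxoprop-1-enyl]-2,3-dihydro-1-benzofuran-3-carboxylate (CNP0529351.1) | COC(=O)/C=C/c1cc(O)c2c(c1)[C@@H](C(=O)OC)[C@H](c1ccc(O)c(O)c1)O2 | target

**Step count:** 15 steps in total. The longest linear sequence is 13 steps (steps 1–7 and 10–15); steps 8–9 form the ring B branch.

**The three steps most likely to fail**

**Step 14 (the one new method).** The tautomerisation of the ortho-quinone to the quinone methide may be slow compared with redox exchange between quinone and product catechol (over-oxidation to the benzofuran) and with additions to the quinone ring. The quinone methide may also lose H3 and become an achiral 2-aryl cinnamate before O1 closes.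

The fallback uses known chemistry, sets out from imide 10 and comes back at target 23. Ring B is brought in with O4' as a benzyl ether and O3' as a TIPS ether, so that after debenzylation it is a para-alkylphenol and not a catechol. DDQ dehydrogenation of para-alkylphenols to quinone methides with capture by a neighbouring phenol is the established closure of flavans from 1,3-diarylpropanes and of pterocarpans from 2'-hydroxyisoflavans. It needs no ortho-quinone stage and gives a product that cannot enter catechol/quinone redox exchange.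

Purchased 4-(benzyloxy)-3-hydroxybenzaldehyde F1 is silylated (TIPSCl, imidazole, DMF) to 4-(benzyloxy)-3-(triisopropylsilyloxy)benzaldehyde F2. Reduction (NaBH4, MeOH) gives [4-(benzyloxy)-3-(triisopropylsilyloxy)phenyl]methanol F3, and bromination (CBr4, PPh3, CH2Cl2) gives 1-(benzyloxy)-4-(bromomethyl)-2-(triisopropylsilyloxy)benzene F4. Enolate 14 from imide 10 is alkylated with F4 as in step 10 to give the ring B-modified alkylated imide F5. LiOOH as in step 11 gives the corresponding (2S)-acid F6, TMSCHN2 gives its methyl ester F7, and BCl3/pentamethylbenzene as in step 13 gives the O1,O4'-diphenol F8 (O7 and O3' still silylated). DDQ (1.0 equiv., CH2Cl2, 0 °C) should then close the ring to the bis-silylated trans-dihydrobenzofuran F9, and TBAF/AcOH as in step 15, acting on both silyl groups, should give 23.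

**Step 10.** The sodium enolate may add in conjugate fashion to the acrylate of a second molecule. The hindered, ortho-substituted enolate may also alkylate slowly, so that remaining base epimerises the product and the diastereoselectivity erodes.

The fallback sets out from acid 7 and aldehyde 11 and comes back at acid 17; steps 8 and 9 fall away. A boron enolate is neither strongly basic nor a Michael donor toward the acrylate. An Evans syn aldol followed by ionic deoxygenation of the electron-rich benzylic alcohol gives the same C3 centre. Because the boron aldol uses the enolate face opposite to that of the chelated alkylation, the enantiomeric auxiliary is needed.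

Acid 7 is coupled (PivCl, Et3N, LiCl, THF) with (R)-4-benzyl-2-oxazolidinone to the (4R)-arylacetyl imide F10. Enolisation with Bu2BOTf/i-Pr2NEt (CH2Cl2, −78 °C), addition of 11 and work-up with H2O2 in pH 7 buffer should give the (2R,3R)-syn aldol F11. Et3SiH/TFA (CH2Cl2, −20 °C) removes the benzylic hydroxyl by hydride capture of the para-alkoxybenzyl cation and gives the (4R,2S)-deoxygenated imide F12, the diastereomer of 15 that carries the enantiomeric auxiliary. LiOOH as in step 11 then gives 17.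

**Step 5.** Oxidative addition and transmetalation at the bromide flanked by the benzyloxy group may be slow, so that protodebromination or Heck-type consumption of the acrylate competes with C–C coupling.

The fallback sets out from bromide 5 and comes back at acid 7; steps 5 and 6 fall away. The two-carbon unit comes from a vinyl boronate and the acid level is reached by oxidation. Suzuki–Miyaura coupling of 5 with (E)-2-(2-ethoxyvinyl)-4,4,5,5-tetramethyl-1,3,2-dioxaborolane (Pd(OAc)2, SPhos, K3PO4, THF/H2O, 50 °C) should give the aryl enol ether F13. Hydrolysis (1 M HCl, THF, rt) gives the arylacetaldehyde F14, and Pinnick oxidation (NaClO2, NaH2PO4, 2-methyl-2-butene, t-BuOH/H2O) gives 7.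

**Further compounds**
F1 | step 14 | 4-(benzyloxy)-3-hydroxybenzaldehyde (purchased) | O=Cc1ccc(OCc2ccccc2)c(O)c1
F2 | step 14 | 4-(benzyloxy)-3-(triisopropylsilyloxy)benzaldehyde | O=Cc1ccc(OCc2ccccc2)c(O[Si](C(C)C)(C(C)C)C(C)C)c1
F3 | step 14 | [4-(benzyloxy)-3-(triisopropylsilyloxy)phenyl]methanol | OCc1ccc(OCc2ccccc2)c(O[Si](C(C)C)(C(C)C)C(C)C)c1
F4 | step 14 | 1-(benzyloxy)-4-(bromomethyl)-2-(triisopropylsilyloxy)benzene | BrCc1ccc(OCc2ccccc2)c(O[Si](C(C)C)(C(C)C)C(C)C)c1
F5 | step 14 | (4S)-4-benzyl-3-[(2S)-2-{2-(benzyloxy)-5-[(E)-3-methoxy-3-oxoprop-1-enyl]-3-(triisopropylsilyloxy)phenyl}-3-[4-(benzyloxy)-3-(triisopropylsilyloxy)phenyl]propanoyl]oxazolidin-2-one | COC(=O)/C=C/c1cc(O[Si](C(C)C)(C(C)C)C(C)C)c(OCc2ccccc2)c([C@@H](C(=O)N2[C@@H](Cc3ccccc3)COC2=O)Cc2ccc(OCc3ccccc3)c(O[Si](C(C)C)(C(C)C)C(C)C)c2)c1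
F6 | step 14 | (2S)-2-{2-(benzyloxy)-5-[(E)-3-methoxy-3-oxoprop-1-enyl]-3-(triisopropylsilyloxy)phenyl}-3-[4-(benzyloxy)-3-(triisopropylsilyloxy)phenyl]propanoic acid | COC(=O)/C=C/c1cc(O[Si](C(C)C)(C(C)C)C(C)C)c(OCc2ccccc2)c([C@@H](C(=O)O)Cc2ccc(OCc3ccccc3)c(O[Si](C(C)C)(C(C)C)C(C)C)c2)c1
F7 | step 14 | methyl (2S)-2-{2-(benzyloxy)-5-[(E)-3-methoxy-3-oxoprop-1-enyl]-3-(triisopropylsilyloxy)phenyl}-3-[4-(benzyloxy)-3-(triisopropylsilyloxy)phenyl]propanoate | COC(=O)/C=C/c1cc(O[Si](C(C)C)(C(C)C)C(C)C)c(OCc2ccccc2)c([C@@H](C(=O)OC)Cc2ccc(OCc3ccccc3)c(O[Si](C(C)C)(C(C)C)C(C)C)c2)c1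
F8 | step 14 | methyl (2S)-2-{2-hydroxy-5-[(E)-3-methoxy-3-oxoprop-1-enyl]-3-(triisopropylsilyloxy)phenyl}-3-[4-hydroxy-3-(triisopropylsilyloxy)phenyl]propanoate | COC(=O)/C=C/c1cc(O[Si](C(C)C)(C(C)C)C(C)C)c(O)c([C@@H](C(=O)OC)Cc2ccc(O)c(O[Si](C(C)C)(C(C)C)C(C)C)c2)c1
F9 | step 14 | methyl (2R,3R)-2-[4-hydroxy-3-(triisopropylsilyloxy)phenyl]-5-[(E)-3-methoxy-3-oxoprop-1-enyl]-7-(triisopropylsilyloxy)-2,3-dihydro-1-benzofuran-3-carboxylate | COC(=O)/C=C/c1cc(O[Si](C(C)C)(C(C)C)C(C)C)c2c(c1)[C@@H](C(=O)OC)[C@H](c1ccc(O)c(O[Si](C(C)C)(C(C)C)C(C)C)c1)O2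
F10 | step 10 | (4R)-4-benzyl-3-(2-{2-(benzyloxy)-5-[(E)-3-methoxy-3-oxoprop-1-enyl]-3-(triisopropylsilyloxy)phenyl}acetyl)oxazolidin-2-one | COC(=O)/C=C/c1cc(O[Si](C(C)C)(C(C)C)C(C)C)c(OCc2ccccc2)c(CC(=O)N2[C@H](Cc3ccccc3)COC2=O)c1
F11 | step 10 | (4R)-4-benzyl-3-[(2R,3R)-2-{2-(benzyloxy)-5-[(E)-3-methoxy-3-oxoprop-1-enyl]-3-(triisopropylsilyloxy)phenyl}-3-[3,4-bis(benzyloxy)phenyl]-3-hydroxypropanoyl]oxazolidin-2-one | COC(=O)/C=C/c1cc(O[Si](C(C)C)(C(C)C)C(C)C)c(OCc2ccccc2)c([C@@H](C(=O)N2[C@H](Cc3ccccc3)COC2=O)[C@@H](O)c2ccc(OCc3ccccc3)c(OCc3ccccc3)c2)c1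
F12 | step 10 | (4R)-4-benzyl-3-[(2S)-2-{2-(benzyloxy)-5-[(E)-3-methoxy-3-oxoprop-1-enyl]-3-(triisopropylsilyloxy)phenyl}-3-[3,4-bis(benzyloxy)phenyl]propanoyl]oxazolidin-2-one | COC(=O)/C=C/c1cc(O[Si](C(C)C)(C(C)C)C(C)C)c(OCc2ccccc2)c([C@@H](C(=O)N2[C@H](Cc3ccccc3)COC2=O)Cc2ccc(OCc3ccccc3)c(OCc3ccccc3)c2)c1
F13 | step 5 | methyl (E)-3-{4-(benzyloxy)-3-[(E)-2-ethoxyvinyl]-5-(triisopropylsilyloxy)phenyl}prop-2-enoate | COC(=O)/C=C/c1cc(O[Si](C(C)C)(C(C)C)C(C)C)c(OCc2ccccc2)c(/C=C/OCC)c1
F14 | step 5 | methyl (E)-3-[4-(benzyloxy)-3-(2-oxoethyl)-5-(triisopropylsilyloxy)phenyl]prop-2-enoate | COC(=O)/C=C/c1cc(O[Si](C(C)C)(C(C)C)C(C)C)c(OCc2ccccc2)c(CC=O)c1
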